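**Retrosynthetic overview**

1. (-)-Cubebininolide is (3R,4R)-3,4-bis(3,4,5-trimethoxybenzyl)butyrolactone (lactone locants O1, C2 (C=O), C3, C4, C5; Ar = 3,4,5-trimethoxyphenyl). Both arene rings are bought; the lactone is the only ring made and it is closed last, at the C4–C5 bond.
2. Key disconnection C4–C5: 5-exo-trig closure of an (acyloxy)methyl radical (C5, from an iodomethyl ester of the C2 carboxyl) onto an (E)-styrene. One operation closes the lactone, sets C4 trans to C3 and turns the styrene into the second ArCH2 group.
3. Enabling feature: C5 is an unsubstituted CH2 bonded only to O1 and C4, and C4 carries an exocyclic benzylic carbon. C4 and that carbon can therefore be the two carbons of a styrene that accepts the C5 radical at C4 and leaves a radical stabilised by the trimethoxyphenyl ring.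
4. The radical precursor comes from a (2R)-acid, made by auxiliary-controlled alpha-benzylation of an N-[(E)-4-arylbut-3-enoyl]oxazolidinone (sets C3), itself from Heck arylation of but-3-enoic acid. C5 enters as ClCH2 from chloromethyl chlorosulfate.

Key step: step 7

Remark: the aryl iodide, but-3-enoic acid, the (R)-oxazolidinone, the benzylic bromide and all reagents are assumed to be purchasable.

**Route**

Step 1
Reactants: 1 5-iodo-1,2,3-trimethoxybenzene; 2 but-3-enoic acid
Product: 3 (E)-4-(3,4,5-trimethoxyphenyl)but-3-enoic acid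
Conditions: Pd(OAc)2 (2 mol%), P(o-tol)3 (4 mol%), Et3N, MeCN, 80 °C; then 1 M HCl
Reagents that add atoms: none
Why: Mizoroki-Heck reaction: oxidative addition of the aryl iodide to zerovalent palladium, syn-carbopalladation with the aryl group going to the terminal carbon and beta-hydride elimination towards the benzylic hydrogen should give the aryl-conjugated (E)-alkene, the usual outcome for but-3-enoic acid, and no stereocentre is formed.

Step 2
Reactants: 3 (E)-4-(3,4,5-trimethoxyphenyl)but-3-enoic acid; 4 (R)-4-benzyloxazolidin-2-one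
Product: 6 (R)-4-benzyl-3-[(E)-4-(3,4,5-trimethoxyphenyl)but-3-enoyl]oxazolidin-2-one, via mixed pivalic anhydride 5 (not isolated)
Conditions: PivCl, Et3N, THF, -20 °C; then 4, LiCl, -20 °C to rt
Reagents that add atoms: none
Why: N-Acylation of an oxazolidinone by a mixed pivalic anhydride under LiCl/Et3N activation, mild enough that the double bond should stay in its aryl-conjugated beta,gamma position; no stereocentre is formed.

Step 3
Reactants: 6 (R)-4-benzyl-3-[(E)-4-(3,4,5-trimethoxyphenyl)but-3-enoyl]oxazolidin-2-one; 7 3,4,5-trimethoxybenzyl bromide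
Product: 9 (R)-4-benzyl-3-[(2R,3E)-2-(3,4,5-trimethoxybenzyl)-4-(3,4,5-trimethoxyphenyl)but-3-enoyl]oxazolidin-2-one, via sodium dienolate 8 (not isolated)
Conditions: NaN(SiMe3)2, THF, -78 °C; then 7, -78 to -40 °C; AcOH quench
Reagents that add atoms: none
Why: Evans asymmetric alkylation: deprotonation gives the sodium-chelated (Z)-enolate of the extended dienolate 8 (the styryl group turned away from the auxiliary by allylic strain), which should react with the benzylic bromide at the alpha-carbon and on the face opposite the ring benzyl group of the (R)-auxiliary, so that the new centre, the later C3, is (R).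

Step 4
Reactants: 9 (R)-4-benzyl-3-[(2R,3E)-2-(3,4,5-trimethoxybenzyl)-4-(3,4,5-trimethoxyphenyl)but-3-enoyl]oxazolidin-2-one
Product: 11 (2R,3E)-2-(3,4,5-trimethoxybenzyl)-4-(3,4,5-trimethoxyphenyl)but-3-enoic acid, via peroxy acid 10 (not isolated)
Conditions: LiOH, H2O2, THF/H2O (3:1), 0 °C; then Na2SO3; then HCl to pH 3
Reagents that add atoms: hydrogen peroxide (acting as LiOOH), OO
Why: Hydroperoxide cleavage of the N-acyloxazolidinone: LiOOH attacks the exocyclic carbonyl selectively, the peroxy acid 10 is reduced by sulfite, and at 0 °C the acid is released as a carboxylate that is no longer enolisable, so the alpha-centre should keep its configuration and the auxiliary is recovered.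

Step 5
Reactants: 11 (2R,3E)-2-(3,4,5-trimethoxybenzyl)-4-(3,4,5-trimethoxyphenyl)but-3-enoic acid
Product: 12 chloromethyl (2R,3E)-2-(3,4,5-trimethoxybenzyl)-4-(3,4,5-trimethoxyphenyl)but-3-enoate
Conditions: ClCH2OSO2Cl, NaHCO3, Bu4NHSO4 (cat.), CH2Cl2/H2O, 0 °C to rt
Reagents that add atoms: chloromethyl chlorosulfate, ClCOS(=O)(=O)Cl
Why: Carboxylate O-alkylation (SN2 at the CH2 of chloromethyl chlorosulfate, chlorosulfate leaving) under phase-transfer catalysis at near-neutral pH, the standard chloromethyl ester synthesis, which brings in the carbon that becomes C5 without touching the acidic alpha-centre.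

Step 6
Reactants: 12 chloromethyl (2R,3E)-2-(3,4,5-trimethoxybenzyl)-4-(3,4,5-trimethoxyphenyl)but-3-enoate
Product: 13 iodomethyl (2R,3E)-2-(3,4,5-trimethoxybenzyl)-4-(3,4,5-trimethoxyphenyl)but-3-enoate
Conditions: NaI, acetone, rt, dark; used directly
Reagents that add atoms: NaI, [Na+].[I-]
Why: Finkelstein reaction: SN2 exchange of chloride for iodide, driven by precipitation of NaCl from acetone, gives the iodomethyl ester that is the better radical precursor, with no base present to epimerise the alpha-centre.

Step 7
Reactants: 13 iodomethyl (2R,3E)-2-(3,4,5-trimethoxybenzyl)-4-(3,4,5-trimethoxyphenyl)but-3-enoate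
Product: 16 (-)-cubebininolide = (3R,4R)-3,4-bis(3,4,5-trimethoxybenzyl)dihydrofuran-2(3H)-one, via acyloxymethyl radical 14 (not isolated), via benzylic radical 15 (not isolated)
Conditions: Bu3SnH (1.3 equiv) and AIBN (0.2 equiv) added by syringe pump over 8 h, PhH (0.005 M), 80 °C; KF work-up
Reagents that add atoms: none
Why: The stannyl radical abstracts iodine from 13 to give the primary, oxygen-substituted radical 14, which after rotation of the ester into its E rotamer (the geometry of a lactone) adds to the styrene carbon remote from the aryl ring, forming the C4–C5 bond and the benzylic radical 15, which takes hydrogen from Bu3SnH to become the second ArCH2 group and passes on the chain. The closest known reaction type is the tin hydride ring closure of (alk-3-enoyloxy)methyl radicals from halomethyl but-3-enoates to butyrolactones, together with the general acceleration of hexenyl-type closures by an aryl group on the alkene terminus. The lactone ring (O1, C2, C3, C4, C5) closes in the 5-exo-trig mode. The new stereocentre C4 is controlled by the existing C3 centre: in the chair-like transition state the C3 benzyl group and the styryl arm should both sit pseudo-equatorial, which places the two ArCH2 groups trans and makes C4 (R). The step needs ring closure to outrun hydrogen transfer to 14 and 5-exo attack to beat 6-endo attack; the first is secured by the aryl-conjugated acceptor and by slow addition of Bu3SnH at high dilution and 80 °C, the second by the aryl group, which shields the benzylic carbon and makes attack at C4 give the stabilised radical. Any cis isomer is to be removed by chromatography and not by base, because epimerisation at C3 would lead to the enantiomer.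

**Compound list**

1 | 5-iodo-1,2,3-trimethoxybenzene | COc1cc(I)cc(OC)c1OC | starting material
2 | but-3-enoic acid | C=CCC(=O)O | starting material
3 | (E)-4-(3,4,5-trimethoxyphenyl)but-3-enoic acid | OC(=O)C/C=C/c1cc(OC)c(OC)c(OC)c1 | intermediate
4 | (R)-4-benzyloxazolidin-2-one | O=C1OC[C@@H](Cc2ccccc2)N1 | starting material
5 | pivalic (E)-4-(3,4,5-trimethoxyphenyl)but-3-enoic anhydride | CC(C)(C)C(=O)OC(=O)C/C=C/c1cc(OC)c(OC)c(OC)c1 | intermediate
6 | (R)-4-benzyl-3-[(E)-4-(3,4,5-trimethoxyphenyl)but-3-enoyl]oxazolidin-2-one | O=C1OC[C@@H](Cc2ccccc2)N1C(=O)C/C=C/c1cc(OC)c(OC)c(OC)c1 | intermediate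
7 | 3,4,5-trimethoxybenzyl bromide | COc1cc(CBr)cc(OC)c1OC | starting material
8 | sodium (1Z,3E)-dienolate of 6 | O=C1OC[C@@H](Cc2ccccc2)N1/C([O-])=C/C=C/c1cc(OC)c(OC)c(OC)c1.[Na+] | intermediate
9 | (R)-4-benzyl-3-[(2R,3E)-2-(3,4,5-trimethoxybenzyl)-4-(3,4,5-trimethoxyphenyl)but-3-enoyl]oxazolidin-2-one | O=C1OC[C@@H](Cc2ccccc2)N1C(=O)[C@H](Cc1cc(OC)c(OC)c(OC)c1)/C=C/c1cc(OC)c(OC)c(OC)c1 | intermediate
10 | (2R,3E)-2-(3,4,5-trimethoxybenzyl)-4-(3,4,5-trimethoxyphenyl)but-3-eneperoxoic acid | OOC(=O)[C@H](Cc1cc(OC)c(OC)c(OC)c1)/C=C/c1cc(OC)c(OC)c(OC)c1 | intermediate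
11 | (2R,3E)-2-(3,4,5-trimethoxybenzyl)-4-(3,4,5-trimethoxyphenyl)but-3-enoic acid | OC(=O)[C@H](Cc1cc(OC)c(OC)c(OC)c1)/C=C/c1cc(OC)c(OC)c(OC)c1 | intermediate
12 | chloromethyl (2R,3E)-2-(3,4,5-trimethoxybenzyl)-4-(3,4,5-trimethoxyphenyl)but-3-enoate | ClCOC(=O)[C@H](Cc1cc(OC)c(OC)c(OC)c1)/C=C/c1cc(OC)c(OC)c(OC)c1 | intermediate
13 | iodomethyl (2R,3E)-2-(3,4,5-trimethoxybenzyl)-4-(3,4,5-trimethoxyphenyl)but-3-enoate | ICOC(=O)[C@H](Cc1cc(OC)c(OC)c(OC)c1)/C=C/c1cc(OC)c(OC)c(OC)c1 | intermediate
14 | {[(2R,3E)-2-(3,4,5-trimethoxybenzyl)-4-(3,4,5-trimethoxyphenyl)but-3-enoyl]oxy}methyl radical | [CH2]OC(=O)[C@H](Cc1cc(OC)c(OC)c(OC)c1)/C=C/c1cc(OC)c(OC)c(OC)c1 | intermediate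
15 | benzylic radical of the closed (3R,4R)-lactone (radical centre on the ArCH carbon attached to C4) | COc1cc([CH][C@H]2COC(=O)[C@@H]2Cc2cc(OC)c(OC)c(OC)c2)cc(OC)c1OC | intermediate
16 | (-)-cubebininolide, (3R,4R)-3,4-bis(3,4,5-trimethoxybenzyl)dihydrofuran-2(3H)-one | COc1cc(C[C@H]2COC(=O)[C@@H]2Cc2cc(OC)c(OC)c(OC)c2)cc(OC)c1OC | target

**Step count and risks**

Total steps: 7. Longest linear sequence: 7 steps (1 or 2 to 16).

Steps most likely to fail, in order of risk:

Step 7. What may go wrong: hydrogen transfer from Bu3SnH to radical 14 before the ester has rotated into the rotamer that can cyclise (simple reduction of the C–I bond); 1,5-hydrogen transfer from the benzylic CH2 on C3 to the radical centre; or weak facial discrimination at C4.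
Fallback: replace the ester tether by a silicon ether, whose radical closure through a six-membered chair is fast, and use the hidden C2 symmetry of the carbon skeleton at the end. The fallback sets out from imide 9.
- Reductive removal of the auxiliary (LiBH4, MeOH, Et2O, 0 °C) should give (2R,3E)-2-(3,4,5-trimethoxybenzyl)-4-(3,4,5-trimethoxyphenyl)but-3-en-1-ol F1.
- Silylation with (bromomethyl)chlorodimethylsilane, Et3N and DMAP in CH2Cl2 should give its (bromomethyl)dimethylsilyl ether F2.
- Bu3SnH/AIBN in PhH at 80 °C should close the silylmethyl radical 6-exo onto the same styrene carbon (C4), with both substituents equatorial, to give (4R,5R)-2,2-dimethyl-4,5-bis(3,4,5-trimethoxybenzyl)-1,2-oxasilinane F3.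
- Tamao oxidation (KF, KHCO3, H2O2, THF/MeOH) should give (2R,3R)-2,3-bis(3,4,5-trimethoxybenzyl)butane-1,4-diol F4.
- Ag2CO3 on Celite in refluxing PhH should oxidise one CH2OH group through (3R,4R)-3,4-bis(3,4,5-trimethoxybenzyl)tetrahydrofuran-2-ol F5 to the lactone. Because the two CH2OH groups of the C2-symmetric diol are homotopic, either one leads to the same lactone, and the route is rejoined at target 16.

Step 4. What may go wrong: base-induced epimerisation or migration of the double bond into conjugation at the doubly activated alpha-carbon, or hydroperoxide attack at the ring carbonyl of the hindered imide (ring opening of the auxiliary).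
Fallback: cleave with a soft, weakly basic nucleophile and hydrolyse without base. Setting out from imide 9, LiSEt (from EtSH and n-BuLi) in THF at 0 °C should give S-ethyl (2R,3E)-2-(3,4,5-trimethoxybenzyl)-4-(3,4,5-trimethoxyphenyl)but-3-enethioate F6 and free auxiliary 4. Silver-assisted hydrolysis (AgNO3, 2,6-lutidine, THF/H2O, rt) should then give acid 11, where the route is rejoined.

Step 3. What may go wrong: alkylation at the gamma-carbon of the dienolate, incomplete facial control, or proton exchange between product and enolate that erodes the new centre.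
Fallback: drop the covalent auxiliary and alkylate the free acid, a known method for beta,gamma-unsaturated acids. Setting out from acid 3 and bromide 7, n-BuLi (4 equiv) and a C2-symmetric chiral tetramine in THF at 0 °C should give the dilithium enediolate F7 as a mixed aggregate with the chiral dilithium amide. The enantiomer of the tetramine is chosen so that the (R)-acid results. Addition of 7 at -78 °C and acidic extraction, which also recovers the tetramine, should give acid 11 directly, bypassing steps 2 to 4; the route is rejoined at 11.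

**Further compounds**

F1 | step 7 | (2R,3E)-2-(3,4,5-trimethoxybenzyl)-4-(3,4,5-trimethoxyphenyl)but-3-en-1-ol | OC[C@H](Cc1cc(OC)c(OC)c(OC)c1)/C=C/c1cc(OC)c(OC)c(OC)c1
F2 | step 7 | (bromomethyl)dimethylsilyl ether of F1 | BrC[Si](C)(C)OC[C@H](Cc1cc(OC)c(OC)c(OC)c1)/C=C/c1cc(OC)c(OC)c(OC)c1
F3 | step 7 | (4R,5R)-2,2-dimethyl-4,5-bis(3,4,5-trimethoxybenzyl)-1,2-oxasilinane | C[Si]1(C)OC[C@H](Cc2cc(OC)c(OC)c(OC)c2)[C@@H](Cc2cc(OC)c(OC)c(OC)c2)C1
F4 | step 7 | (2R,3R)-2,3-bis(3,4,5-trimethoxybenzyl)butane-1,4-diol | OC[C@H](Cc1cc(OC)c(OC)c(OC)c1)[C@H](CO)Cc1cc(OC)c(OC)c(OC)c1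
F5 | step 7 | (3R,4R)-3,4-bis(3,4,5-trimethoxybenzyl)tetrahydrofuran-2-ol (anomer mixture) | COc1cc(C[C@H]2COC(O)[C@@H]2Cc2cc(OC)c(OC)c(OC)c2)cc(OC)c1OC
F6 | step 4 | S-ethyl (2R,3E)-2-(3,4,5-trimethoxybenzyl)-4-(3,4,5-trimethoxyphenyl)but-3-enethioate | CCSC(=O)[C@H](Cc1cc(OC)c(OC)c(OC)c1)/C=C/c1cc(OC)c(OC)c(OC)c1
F7 | step 3 | dilithium enediolate of acid 3 | [Li+].[Li+].[O-]C([O-])=C/C=C/c1cc(OC)c(OC)c(OC)c1
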